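**Retrosynthetic overview**
- Ascomindone B is cut back to a protected 2,3-diaryl-4-hydroxy-6-methoxyindenone; the five phenols are unmasked last with BCl3.
- The indenone benzene ring (ring A) and cyclopentenone (ring B) are disconnected together: ring B at C3–aryl and C2=C3 (aryllithium of ring E plus a Z-arylidene hydroxyphthalide), ring A by a Brassard-diene Diels–Alder benzannulation on an α-bromo-γ-arylidenebutenolide; both closures are run in one flask.
- The arylidenebutenolide comes from the aldehyde of the diaryl ether (rings C–O–D) and 3-bromofuran-2(5H)-one by vinylogous aldol condensation.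
- The diaryl ether comes from a Smiles rearrangement of a depside built from a 2,3-dioxygenated 5-methoxybenzaldehyde and 2,6-dihydroxy-4-methylbenzoic acid.
- Ring order: rings C, D and E are bought as benzenoid starting materials, a butenolide is carried as a sacrificial ring, then ring A and ring B close in the same operation.

Assumption: the target has no stereocentre and no specified atropisomerism, so it is made as the single achiral compound drawn; the only stereo-element in the route is a transient Z alkene.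

**Step 1**
Reactants: 1 3-bromo-2-hydroxy-5-methoxybenzaldehyde
Product: 2 2,3-dihydroxy-5-methoxybenzaldehyde
Conditions: aq. NaOH (3 M), Cu powder (5 mol %), reflux, N2; then HCl
Reagents that add atoms: sodium hydroxide [Na+].[OH-]
Why: Copper-mediated Ullmann-type hydroxylation of an ortho-bromophenoxide (the 5-bromovanillin to 5-hydroxyvanillin reaction), with the aldehyde protected from Cannizzaro chemistry because the ring is a phenoxide.

**Step 2**
Reactants: 2 2,3-dihydroxy-5-methoxybenzaldehyde
Product: 3 2-hydroxy-5-methoxy-3-(propan-2-yloxy)benzaldehyde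
Conditions: NaH (2.2 equiv), DMSO, 25 °C; 2-iodopropane (1.2 equiv)
Reagents that add atoms: 2-iodopropane CC(C)I
Why: Williamson etherification of the dianion, in which the free C-3 phenoxide is far more nucleophilic than the C-2 phenoxide chelated to the aldehyde, so only O-3 is alkylated.

**Step 3**
Reactants: 3 2-hydroxy-5-methoxy-3-(propan-2-yloxy)benzaldehyde, 4 2,6-dihydroxy-4-methylbenzoic acid
Product: 5 2-formyl-4-methoxy-6-(propan-2-yloxy)phenyl 2,6-dihydroxy-4-methylbenzoate
Conditions: (CF3CO)2O, toluene, 0 to 25 °C; aq. NaHCO3 work-up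
Reagents that add atoms: none
Why: Mixed-anhydride esterification (the trifluoroacetic anhydride depside synthesis): the acid is activated as its trifluoroacetyl mixed anhydride and acylates the only phenol of 3, while the isopropyl ether tolerates the acid released.

**Step 4**
Reactants: 5 2-formyl-4-methoxy-6-(propan-2-yloxy)phenyl 2,6-dihydroxy-4-methylbenzoate
Product: 7 methyl 2-[2-formyl-4-methoxy-6-(propan-2-yloxy)phenoxy]-6-methoxy-4-methylbenzoate, via diaryl ether acid 6 (not isolated)
Conditions: K2CO3, DMSO, 60 °C; then MeI, 25 °C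
Reagents that add atoms: iodomethane CI
Why: Smiles rearrangement of a depside, in which an ortho-phenoxide of the acyl ring attacks the formyl-activated ipso carbon through a six-membered spiro Meisenheimer intermediate and expels the carboxylate, followed by O-methylation of the carboxylate and the remaining phenoxide in the same pot.

**Step 5**
Reactants: 8 furan-2(5H)-one
Product: 10 3-bromofuran-2(5H)-one, via trans-dibromolactone 9 (not isolated)
Conditions: Br2, CH2Cl2, 0 to 25 °C; then Et3N, 0 °C
Reagents that add atoms: bromine BrBr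
Why: Anti bromination of the alkene followed by E1cB dehydrobromination, in which the acidic α-hydrogen is removed and the β-bromide leaves, so the bromine stays at C-3.

**Step 6**
Reactants: 7 methyl 2-[2-formyl-4-methoxy-6-(propan-2-yloxy)phenoxy]-6-methoxy-4-methylbenzoate, 10 3-bromofuran-2(5H)-one
Product: 13 methyl 2-[2-[(Z)-(4-bromo-5-oxofuran-2(5H)-ylidene)methyl]-4-methoxy-6-(propan-2-yloxy)phenoxy]-6-methoxy-4-methylbenzoate, via silyloxyfuran 11 (not isolated), via silyl aldol adduct 12 (not isolated)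
Conditions: TBSOTf, iPr2NEt, CH2Cl2, −78 to 0 °C; then DBU, 25 °C
Reagents that add atoms: none
Why: Vinylogous Mukaiyama aldol addition of the in situ 2-silyloxyfuran at its C-5 followed by DBU-induced E1cB loss of silanolate, which gives the thermodynamically preferred Z-arylidenebutenolide.

**Step 7**
Reactants: 14 methyl (E)-3-methoxybut-2-enoate
Product: 15 [(1,3-dimethoxybuta-1,3-dien-1-yl)oxy]trimethylsilane (Brassard diene)
Conditions: LiN(iPr)2, THF, −78 °C; Me3SiCl, −78 to 0 °C
Reagents that add atoms: chlorotrimethylsilane C[Si](C)(C)Cl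
Why: Kinetic γ-deprotonation of the vinylogous ester and O-silylation of the dienolate, the standard preparation of Brassard's diene.

**Step 8**
Reactants: 16 5-methylbenzene-1,3-diol (orcinol)
Product: 17 1,3-bis(methoxymethoxy)-5-methylbenzene
Conditions: NaH, MOMCl, DMF, 0 to 25 °C
Reagents that add atoms: chloromethyl methyl ether COCCl
Why: Double Williamson etherification, which installs two acetal groups that both protect the phenols and direct the later ortho-lithiation.

**Step 9**
Reactants: 13 methyl 2-[2-[(Z)-(4-bromo-5-oxofuran-2(5H)-ylidene)methyl]-4-methoxy-6-(propan-2-yloxy)phenoxy]-6-methoxy-4-methylbenzoate, 15 [(1,3-dimethoxybuta-1,3-dien-1-yl)oxy]trimethylsilane, 17 1,3-bis(methoxymethoxy)-5-methylbenzene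
Product: 23 methyl 2-[2-[3-[2,6-bis(methoxymethoxy)-4-methylphenyl]-4-hydroxy-6-methoxy-1-oxo-1H-inden-2-yl]-4-methoxy-6-(propan-2-yloxy)phenoxy]-6-methoxy-4-methylbenzoate, via aryllithium 18 (not isolated), via Diels–Alder adduct 19 (not isolated), via arylidene hydroxyphthalide 20 (not isolated), via open diketone 21 (not isolated), via hydroxyindanone 22 (not isolated)
Conditions: 13, 15 (1.5 equiv), toluene, 90 °C; DBU, 25 °C; volatiles off in vacuo; THF, 18 (4 equiv, from 17, n-BuLi, THF, 0 °C), −78 to 0 °C; 1 M HCl, 25 °C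
Reagents that add atoms: none
Why: Proposed new method: the nucleophilic CH2 terminus of diene 15 bonds to the bromine-free β-carbon (C-4) of the bromobutenolide and its ketene-acetal carbon to the bromine-bearing C-3, so that DBU-promoted loss of HBr and MeOSiMe3 aromatises adduct 19 to ring A with the phenol next to the lactone carbonyl (20); aryllithium 18 (ortho-lithiation between the two acetal oxygens) then adds to that lactone carbonyl, the ring opens to the enolate of diketone 21, and aldol closure followed by acid dehydration (22 to 23) forms ring B; the closest known reactions are the Brassard-diene/α-halo-enone Diels–Alder benzannulation and the benzalphthalide plus aryl Grignard synthesis of 2,3-diarylindenones, here telescoped.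

**Step 10**
Reactants: 23 methyl 2-[2-[3-[2,6-bis(methoxymethoxy)-4-methylphenyl]-4-hydroxy-6-methoxy-1-oxo-1H-inden-2-yl]-4-methoxy-6-(propan-2-yloxy)phenoxy]-6-methoxy-4-methylbenzoate
Product: 24 methyl 2-[2-[3-(2,6-dihydroxy-4-methylphenyl)-4-hydroxy-6-methoxy-1-oxo-1H-inden-2-yl]-6-hydroxy-4-methoxyphenoxy]-6-hydroxy-4-methylbenzoate (Ascomindone B)
Conditions: BCl3 (8 equiv), CH2Cl2, −78 to 0 °C; H2O
Reagents that add atoms: none
Why: Lewis-acid ether cleavage in which BCl3 removes the two acetals and the isopropyl ether and, by chelation to the ester carbonyl, only the methyl ether ortho to it, while the two non-chelated methyl ethers and the hindered methyl ester remain.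

**Compound list**
1 | 3-bromo-2-hydroxy-5-methoxybenzaldehyde | O=Cc1cc(OC)cc(Br)c1O | starting material
2 | 2,3-dihydroxy-5-methoxybenzaldehyde | O=Cc1cc(OC)cc(O)c1O | intermediate
3 | 2-hydroxy-5-methoxy-3-(propan-2-yloxy)benzaldehyde | O=Cc1cc(OC)cc(OC(C)C)c1O | intermediate
4 | 2,6-dihydroxy-4-methylbenzoic acid | Cc1cc(O)c(C(=O)O)c(O)c1 | starting material
5 | 2-formyl-4-methoxy-6-(propan-2-yloxy)phenyl 2,6-dihydroxy-4-methylbenzoate | Cc1cc(O)c(C(=O)Oc2c(C=O)cc(OC)cc2OC(C)C)c(O)c1 | intermediate
6 | 2-[2-formyl-4-methoxy-6-(propan-2-yloxy)phenoxy]-6-hydroxy-4-methylbenzoic acid (formed as its dipotassium salt) | Cc1cc(O)c(C(=O)O)c(Oc2c(C=O)cc(OC)cc2OC(C)C)c1 | intermediate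
7 | methyl 2-[2-formyl-4-methoxy-6-(propan-2-yloxy)phenoxy]-6-methoxy-4-methylbenzoate | COC(=O)c1c(OC)cc(C)cc1Oc1c(C=O)cc(OC)cc1OC(C)C | intermediate
8 | furan-2(5H)-one | O=C1OCC=C1 | starting material
9 | trans-3,4-dibromooxolan-2-one (racemate, one enantiomer drawn) | O=C1OC[C@H](Br)[C@H]1Br | intermediate
10 | 3-bromofuran-2(5H)-one | O=C1OCC=C1Br | intermediate
11 | [(3-bromofuran-2-yl)oxy](tert-butyl)dimethylsilane | CC(C)(C)[Si](C)(C)Oc1occc1Br | intermediate
12 | methyl 2-[2-[(4-bromo-5-oxo-2,5-dihydrofuran-2-yl)(tert-butyldimethylsilyloxy)methyl]-4-methoxy-6-(propan-2-yloxy)phenoxy]-6-methoxy-4-methylbenzoate (racemic diastereomer mixture, stereocentres not controlled) | COC(=O)c1c(OC)cc(C)cc1Oc1c(OC(C)C)cc(OC)cc1C(O[Si](C)(C)C(C)(C)C)C1OC(=O)C(Br)=C1 | intermediate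
13 | methyl 2-[2-[(Z)-(4-bromo-5-oxofuran-2(5H)-ylidene)methyl]-4-methoxy-6-(propan-2-yloxy)phenoxy]-6-methoxy-4-methylbenzoate | COC(=O)c1c(OC)cc(C)cc1Oc1c(OC(C)C)cc(OC)cc1/C=C1\OC(=O)C(Br)=C1 | intermediate
14 | methyl (E)-3-methoxybut-2-enoate | CO/C(C)=C/C(=O)OC | starting material
15 | [(1,3-dimethoxybuta-1,3-dien-1-yl)oxy]trimethylsilane (ketene-acetal geometry not controlled) | C=C(OC)C=C(OC)O[Si](C)(C)C | intermediate
16 | 5-methylbenzene-1,3-diol (orcinol) | Cc1cc(O)cc(O)c1 | starting material
17 | 1,3-bis(methoxymethoxy)-5-methylbenzene | Cc1cc(OCOC)cc(OCOC)c1 | intermediate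
18 | [2,6-bis(methoxymethoxy)-4-methylphenyl]lithium | [Li]c1c(OCOC)cc(C)cc1OCOC | intermediate
19 | methyl 2-[2-[(Z)-[3a-bromo-4,6-dimethoxy-3-oxo-4-(trimethylsilyloxy)-3a,4,7,7a-tetrahydro-2-benzofuran-1(3H)-ylidene]methyl]-4-methoxy-6-(propan-2-yloxy)phenoxy]-6-methoxy-4-methylbenzoate (cis-fused racemate, ketal epimers) | O=C1O/C(=C\c3cc(OC)cc(OC(C)C)c3Oc3cc(C)cc(OC)c3C(=O)OC)C2CC(OC)=CC(OC)(O[Si](C)(C)C)C12Br | intermediate
20 | methyl 2-[2-[(Z)-(4-hydroxy-6-methoxy-3-oxo-2-benzofuran-1(3H)-ylidene)methyl]-4-methoxy-6-(propan-2-yloxy)phenoxy]-6-methoxy-4-methylbenzoate | O=C1O/C(=C\c3cc(OC)cc(OC(C)C)c3Oc3cc(C)cc(OC)c3C(=O)OC)c2cc(OC)cc(O)c12 | intermediate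
21 | methyl 2-[2-[2-[2-[2,6-bis(methoxymethoxy)-4-methylbenzoyl]-3-hydroxy-5-methoxyphenyl]-2-oxoethyl]-4-methoxy-6-(propan-2-yloxy)phenoxy]-6-methoxy-4-methylbenzoate (formed as its lithium enolate) | COC(=O)c1c(OC)cc(C)cc1Oc1c(OC(C)C)cc(OC)cc1CC(=O)c1cc(OC)cc(O)c1C(=O)c1c(OCOC)cc(C)cc1OCOC | intermediate
22 | methyl 2-[2-[3-[2,6-bis(methoxymethoxy)-4-methylphenyl]-3,4-dihydroxy-6-methoxy-1-oxo-2,3-dihydro-1H-inden-2-yl]-4-methoxy-6-(propan-2-yloxy)phenoxy]-6-methoxy-4-methylbenzoate (racemic diastereomer mixture, stereocentres not controlled) | COC(=O)c1c(OC)cc(C)cc1Oc1c(OC(C)C)cc(OC)cc1C1C(=O)c2cc(OC)cc(O)c2C1(O)c1c(OCOC)cc(C)cc1OCOC | intermediate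
23 | methyl 2-[2-[3-[2,6-bis(methoxymethoxy)-4-methylphenyl]-4-hydroxy-6-methoxy-1-oxo-1H-inden-2-yl]-4-methoxy-6-(propan-2-yloxy)phenoxy]-6-methoxy-4-methylbenzoate | COC(=O)c1c(OC)cc(C)cc1Oc1c(OC(C)C)cc(OC)cc1C1=C(c2c(OCOC)cc(C)cc2OCOC)c2c(O)cc(OC)cc2C1=O | intermediate
24 | Ascomindone B, methyl 2-[2-[3-(2,6-dihydroxy-4-methylphenyl)-4-hydroxy-6-methoxy-1-oxo-1H-inden-2-yl]-6-hydroxy-4-methoxyphenoxy]-6-hydroxy-4-methylbenzoate | COC(=O)c1c(O)cc(C)cc1Oc1c(O)cc(OC)cc1C1=C(c2c(O)cc(C)cc2O)c2c(O)cc(OC)cc2C1=O | target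

**Totals**
Total step count: 10. Longest linear sequence: 7 steps (steps 1, 2, 3, 4, 6, 9, 10).

**Three steps most likely to fail**

Step 9 is the riskiest. The diene may react at the exocyclic alkene of 13 or too slowly, aromatisation of 19 may be incomplete, and the aryllithium then meets a crude mixture. The fallback builds ring A before the arylidene is present and sets out from 10 and 15. Their Diels–Alder reaction in toluene at 80 °C gives the cycloadduct 7a-bromo-5,7-dimethoxy-7-(trimethylsilyloxy)-3a,4,7,7a-tetrahydro-2-benzofuran-1(3H)-one F1. DBU converts this to 7-hydroxy-5-methoxy-2-benzofuran-1(3H)-one F2, which is isolated. Its dianion (LiN(iPr)2, 2.2 equiv, THF, −78 °C) adds through the lactone CH2 carbon to aldehyde 7 to give the aldol adduct methyl 2-[2-[hydroxy(4-hydroxy-6-methoxy-3-oxo-1,3-dihydro-2-benzofuran-1-yl)methyl]-4-methoxy-6-(propan-2-yloxy)phenoxy]-6-methoxy-4-methylbenzoate F3. Acid-catalysed dehydration (TsOH, toluene, 80 °C) gives 20 in pure form, where the fallback rejoins the route; 20 is then treated with 18 and dilute HCl as in the second half of step 9 to reach 23.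

Step 4 is the second risk. The ipso carbon of 5 carries only one activating formyl group against two donor oxygens, so the Smiles rearrangement may lose to simple ester cleavage. The fallback replaces the rearrangement by two intermolecular nucleophilic aromatic substitutions and sets out from 3. Commercial 3,5-difluorotoluene is lithiated between the fluorines (LiN(iPr)2, THF, −78 °C) and quenched with ClCO2Me to give methyl 2,6-difluoro-4-methylbenzoate F4. The potassium phenoxide of 3 (K2CO3, DMSO, 110 °C) displaces one fluoride to give methyl 2-fluoro-6-[2-formyl-4-methoxy-6-(propan-2-yloxy)phenoxy]-4-methylbenzoate F5. NaOMe in MeOH/DMF at 60 °C displaces the second fluoride and gives 7, where the fallback rejoins the route; depside 5 is then not needed.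

Step 10 is the third risk. BCl3 must distinguish the chelated methyl ether from two ordinary ones on an electron-rich polyphenol. The fallback separates the cleavages and sets out from 23. HCl in MeOH/THF at 45 °C removes only the two acetals and gives methyl 2-[2-[3-(2,6-dihydroxy-4-methylphenyl)-4-hydroxy-6-methoxy-1-oxo-1H-inden-2-yl]-4-methoxy-6-(propan-2-yloxy)phenoxy]-6-methoxy-4-methylbenzoate F6. AlCl3 in CH2Cl2 at 0 to 25 °C then removes the isopropyl group and the ester-chelated methyl group to give 24, where the fallback rejoins the route.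

**Further compounds**
F1 | step 9 | 7a-bromo-5,7-dimethoxy-7-(trimethylsilyloxy)-3a,4,7,7a-tetrahydro-2-benzofuran-1(3H)-one (cis-fused racemate, ketal epimers) | O=C1OCC2CC(OC)=CC(OC)(O[Si](C)(C)C)C12Br
F2 | step 9 | 7-hydroxy-5-methoxy-2-benzofuran-1(3H)-one | O=C1OCc2cc(OC)cc(O)c12
F3 | step 9 | methyl 2-[2-[hydroxy(4-hydroxy-6-methoxy-3-oxo-1,3-dihydro-2-benzofuran-1-yl)methyl]-4-methoxy-6-(propan-2-yloxy)phenoxy]-6-methoxy-4-methylbenzoate (racemic diastereomer mixture) | COC(=O)c1c(OC)cc(C)cc1Oc1c(OC(C)C)cc(OC)cc1C(O)C1OC(=O)c2c(O)cc(OC)cc12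
F4 | step 4 | methyl 2,6-difluoro-4-methylbenzoate | COC(=O)c1c(F)cc(C)cc1F
F5 | step 4 | methyl 2-fluoro-6-[2-formyl-4-methoxy-6-(propan-2-yloxy)phenoxy]-4-methylbenzoate | COC(=O)c1c(F)cc(C)cc1Oc1c(C=O)cc(OC)cc1OC(C)C
F6 | step 10 | methyl 2-[2-[3-(2,6-dihydroxy-4-methylphenyl)-4-hydroxy-6-methoxy-1-oxo-1H-inden-2-yl]-4-methoxy-6-(propan-2-yloxy)phenoxy]-6-methoxy-4-methylbenzoate | COC(=O)c1c(OC)cc(C)cc1Oc1c(OC(C)C)cc(OC)cc1C1=C(c2c(O)cc(C)cc2O)c2c(O)cc(OC)cc2C1=O
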